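## Retrosynthetic overview
1. The last operation is reversed by cutting C3a–C4 (Dieckmann closure and aromatisation) and O1–C2 (SN2 on an (R)-epoxide). Ring A and the dihydrofuran both fall back to one acyclic epoxy β-diketo β-methoxy-enoate.
2. That chain is cut at the bond between the cinnamoyl C=O and C7. This is C-acylation of a δ-keto-β-methoxy-enoate with 4-acetoxycinnamoyl chloride; ring B is bought.
3. The keto enoate comes from methanolysis of a 6-(epoxyalkyl)-4-methoxy-2-pyranone. This pyranone already holds the OMe and all six ring-A carbons in the right order.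
4. The epoxide comes from Shi epoxidation of the prenylated pyranone, which comes from 4-methoxy-6-methyl-2-pyranone and prenyl bromide.
5. Ring order: oxirane in step 2, sacrificial pyranone opened in step 3, then oxolane and benzene ring A in the same final flask.

Assumption: the stereocentre in the SMILES is read as (S) at C-2 of the dihydrobenzofuran. Compounds 1, 2, 6 and the D-fructose-derived Shi ketone are bought.

## Route

Step 1
Reactants: 1 4-methoxy-6-methyl-2H-pyran-2-one; 2 prenyl bromide (1-bromo-3-methylbut-2-ene)
Product: 3 4-methoxy-6-(4-methylpent-3-en-1-yl)-2H-pyran-2-one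
Conditions: LDA (1.05 equiv), THF–DMPU, –78 °C; then 2, –78 → –20 °C
Reagents that add atoms: none
Why: Vinylogous deprotonation of the 6-methyl group gives a delocalised pyranone anion that alkylates at the exocyclic carbon, and the primary allylic bromide reacts by SN2 (enolate alkylation); no stereocentre is formed.

Step 2
Reactants: 3 4-methoxy-6-(4-methylpent-3-en-1-yl)-2H-pyran-2-one
Product: 4 6-{2-[(2R)-3,3-dimethyloxiran-2-yl]ethyl}-4-methoxy-2H-pyran-2-one
Conditions: D-fructose-derived Shi ketone (0.3 equiv), Oxone, K2CO3, Bu4NHSO4 (cat.), MeCN–DMM / aq. borate–EDTA buffer (pH 10.5), 0 °C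
Reagents that add atoms: Oxone (potassium peroxymonosulfate), [K+].[O-]S(=O)(=O)OO
Why: In this Shi asymmetric epoxidation the chiral dioxirane attacks only the electron-rich trisubstituted alkene (the pyranone C=C bonds are deactivated as vinylogous esters), and the spiro transition state of the D-fructose-derived ketone delivers oxygen to the face that gives the (R)-epoxide, the same sense as (R,R) from trans-alkenes.

Step 3
Reactants: 4 6-{2-[(2R)-3,3-dimethyloxiran-2-yl]ethyl}-4-methoxy-2H-pyran-2-one
Product: 5 methyl (2E)-7-[(2R)-3,3-dimethyloxiran-2-yl]-3-methoxy-5-oxohept-2-enoate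
Conditions: NaOMe (1.2 equiv), MeOH, 0 °C, 1 h; AcOH (1.2 equiv), –20 °C
Reagents that add atoms: sodium methoxide, [Na+].[O-]C
Why: This is alkoxide ring opening (transesterification) of an enol lactone, in which methoxide adds to C-2, the ring oxygen leaves as a conjugated stabilised enolate that pulls the equilibrium, and the cold acid quench gives the keto ester with the ester still cis to the ketone arm (E) and the epoxide stereocentre untouched.

Step 4
Reactants: 6 (E)-4-acetoxycinnamic acid
Product: 7 (E)-4-acetoxycinnamoyl chloride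
Conditions: (COCl)2 (1.2 equiv), DMF (cat.), CH2Cl2, 0 °C → rt; concentrate
Reagents that add atoms: oxalyl chloride, ClC(=O)C(=O)Cl
Why: This is standard Vilsmeier-type acid chloride formation, and the aryl acetate and the E-alkene are inert to it.

Step 5
Reactants: 5 methyl (2E)-7-[(2R)-3,3-dimethyloxiran-2-yl]-3-methoxy-5-oxohept-2-enoate; 7 (E)-4-acetoxycinnamoyl chloride
Product: 10 (2E)-1-[(2S)-4-hydroxy-2-(2-hydroxypropan-2-yl)-6-methoxy-2,3-dihydro-1-benzofuran-7-yl]-3-(4-hydroxyphenyl)prop-2-en-1-one, via C-acylated epoxy triketo ester 8 (not isolated), via 2-alkylideneoxolane 9 (not isolated)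
Conditions: LiHMDS (2.1 equiv, second equiv after 7), THF, –78 → 0 °C; then NaOMe (6 equiv), MeOH, 0 → 60 °C; aq. HCl to pH 5
Reagents that add atoms: none
Why: Proposed new method: the conjugated lithium enolate of 5 is C-acylated at chain C-4, next to the ketone (Claisen-type acylation with an acid chloride, the second equivalent of base taking up the more acidic product 8); methoxide then strips the acetate first, so the B-ring phenoxide switches the enone off as a Michael acceptor; the β-diketonate oxygen on the alkyl-ketone carbon opens the epoxide at its CH carbon by a favoured 5-exo-tet SN2 with inversion, (R) → (S), while C-attack would be a disfavoured 5-(enolendo)-exo-tet closure and the future benzofuran 4-oxygen is still locked as the ester, so only the oxygen next to the acyl-bearing carbon can cyclise; finally the γ-acidic ring CH2 of 9 (comparable to the methyl of a 2-methylchromone) closes on the cis-placed ester in an allowed 6-(enolendo)-exo-trig Dieckmann condensation, and loss of methanol with enolisation makes ring A irreversibly; the closest known reaction types are cyclisation of 1,3-dicarbonyl enolates onto epoxides to give 2-alkylidenetetrahydrofurans and base-induced Claisen aromatisation of pyranones or polyketo esters to phloroglucinols.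

## Compound list
1 | 4-methoxy-6-methyl-2H-pyran-2-one | COC1=CC(=O)OC(C)=C1 | starting material
2 | prenyl bromide (1-bromo-3-methylbut-2-ene) | CC(C)=CCBr | starting material
3 | 4-methoxy-6-(4-methylpent-3-en-1-yl)-2H-pyran-2-one | COC1=CC(=O)OC(CCC=C(C)C)=C1 | intermediate
4 | 6-{2-[(2R)-3,3-dimethyloxiran-2-yl]ethyl}-4-methoxy-2H-pyran-2-one | COC1=CC(=O)OC(CC[C@H]2OC2(C)C)=C1 | intermediate
5 | methyl (2E)-7-[(2R)-3,3-dimethyloxiran-2-yl]-3-methoxy-5-oxohept-2-enoate | COC(=O)/C=C(/OC)CC(=O)CC[C@H]1OC1(C)C | intermediate
6 | (E)-4-acetoxycinnamic acid | CC(=O)Oc1ccc(/C=C/C(=O)O)cc1 | starting material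
7 | (E)-4-acetoxycinnamoyl chloride | CC(=O)Oc1ccc(/C=C/C(=O)Cl)cc1 | intermediate
8 | methyl (2E)-4-[(2E)-3-(4-acetyloxyphenyl)prop-2-enoyl]-7-[(2R)-3,3-dimethyloxiran-2-yl]-3-methoxy-5-oxohept-2-enoate (drawn as the triketo tautomer; chain C-4 is enolised and not a fixed stereocentre) | COC(=O)/C=C(/OC)C(C(=O)/C=C/c1ccc(OC(C)=O)cc1)C(=O)CC[C@H]1OC1(C)C | intermediate
9 | methyl (2E,6E)-7-(4-hydroxyphenyl)-4-[(5S)-5-(2-hydroxypropan-2-yl)oxolan-2-ylidene]-3-methoxy-5-oxohepta-2,6-dienoate (push–pull ylidene C=C, geometry labile) | COC(=O)/C=C(/OC)C(C(=O)/C=C/c1ccc(O)cc1)=C1CC[C@@H](C(C)(C)O)O1 | intermediate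
10 | (2E)-1-[(2S)-4-hydroxy-2-(2-hydroxypropan-2-yl)-6-methoxy-2,3-dihydro-1-benzofuran-7-yl]-3-(4-hydroxyphenyl)prop-2-en-1-one | COc1cc(O)c2c(c1C(=O)/C=C/c1ccc(O)cc1)O[C@H](C(C)(C)O)C2 | target

## Count and risks
Total steps: 5. Longest linear sequence: 4 (steps 1, 2, 3, 5).

**Step 5** is the most likely to fail.
- O- or ester-side acylation of the ambident enolate could compete with the wanted C-acylation.
- The ring CH2 carbanion of 9 could add to the enone instead of the ester.
- The Dieckmann closure on a vinylogous carbonate ester could stall.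

The fallback sets out from 4 and comes back at 10. It makes the arene before the acyl group is present.
- Heating 4 with NaOMe in MeOH (sealed tube, 120–150 °C) opens the pyranone, opens the epoxide and closes the ring. This gives (2S)-2-(2-hydroxypropan-2-yl)-6-methoxy-2,3-dihydro-1-benzofuran-4-ol F1. The two oxygens flanking the side chain are equivalent at this stage, so there is no regiochemical question.
- TIPSCl and imidazole give the 4-O-triisopropylsilyl ether F2.
- n-BuLi (2.2 equiv, THF, 0 °C) lithiates C-7 between the two ether oxygens, with the bulky OTIPS group shielding C-5. N-methoxy-N-methylacetamide then gives the 7-acetyl silyl ether F3.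
- Claisen–Schmidt condensation with 4-hydroxybenzaldehyde (KOH, EtOH) gives the silyl-protected chalcone F4, and TBAF gives 10.

**Step 3** is the second risk. The open form may revert to the pyranone on work-up, or its enolate may open the epoxide too early.

The fallback sets out from 2 and comes back at 5. It never exposes the keto ester to base.
- The lithium enolate of N-methoxy-N-methylacetamide is alkylated with 2 to give N-methoxy-N,5-dimethylhex-4-enamide F5.
- Shi epoxidation with the same ketone gives 3-[(2R)-3,3-dimethyloxiran-2-yl]-N-methoxy-N-methylpropanamide F6.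
- The lithium dienolate of methyl (E)-3-methoxybut-2-enoate (LDA, THF, –78 °C) adds through its γ-carbon. The chelated tetrahedral adduct releases the ketone 5 only on acidic quench.

**Step 2** is the third risk. The ee may be too low for a 2-methyl-2-alkene type olefin, or the pyranone may be lost at pH 10.5.

The fallback sets out from 1 and comes back at 4. It brings the stereocentre in with the electrophile.
- Sharpless epoxidation of 3-methylbut-2-en-1-ol (D-(–)-DIPT, Ti(OiPr)4, TBHP, 4 Å sieves) gives [(2R)-3,3-dimethyloxiran-2-yl]methanol F7.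
- Tf2O and 2,6-lutidine give [(2R)-3,3-dimethyloxiran-2-yl]methyl trifluoromethanesulfonate F8.
- Lithiated 1 (LDA, THF, –78 °C) displaces the primary triflate without touching the stereocentre and gives 4.

## Further compounds
F1 | step 5 | (2S)-2-(2-hydroxypropan-2-yl)-6-methoxy-2,3-dihydro-1-benzofuran-4-ol | COc1cc(O)c2c(c1)O[C@H](C(C)(C)O)C2
F2 | step 5 | 2-[(2S)-6-methoxy-4-(triisopropylsilyloxy)-2,3-dihydro-1-benzofuran-2-yl]propan-2-ol | COc1cc(O[Si](C(C)C)(C(C)C)C(C)C)c2c(c1)O[C@H](C(C)(C)O)C2
F3 | step 5 | 1-[(2S)-2-(2-hydroxypropan-2-yl)-6-methoxy-4-(triisopropylsilyloxy)-2,3-dihydro-1-benzofuran-7-yl]ethan-1-one | COc1cc(O[Si](C(C)C)(C(C)C)C(C)C)c2c(c1C(C)=O)O[C@H](C(C)(C)O)C2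
F4 | step 5 | (2E)-1-[(2S)-2-(2-hydroxypropan-2-yl)-6-methoxy-4-(triisopropylsilyloxy)-2,3-dihydro-1-benzofuran-7-yl]-3-(4-hydroxyphenyl)prop-2-en-1-one | COc1cc(O[Si](C(C)C)(C(C)C)C(C)C)c2c(c1C(=O)/C=C/c1ccc(O)cc1)O[C@H](C(C)(C)O)C2
F5 | step 3 | N-methoxy-N,5-dimethylhex-4-enamide | CON(C)C(=O)CCC=C(C)C
F6 | step 3 | 3-[(2R)-3,3-dimethyloxiran-2-yl]-N-methoxy-N-methylpropanamide | CON(C)C(=O)CC[C@H]1OC1(C)C
F7 | step 2 | [(2R)-3,3-dimethyloxiran-2-yl]methanol | OC[C@H]1OC1(C)C
F8 | step 2 | [(2R)-3,3-dimethyloxiran-2-yl]methyl trifluoromethanesulfonate | O=S(=O)(OC[C@H]1OC1(C)C)C(F)(F)F
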